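## The problem

Target **32** is a 2-oxaspiro[4.5]deca-6,9-dien-8-one. The locants used for every compound below are: C1 (bearing the chain C1'(OAr')–C2'H2OH), O2, C3 (guaiacyl), C4 (CH2OH), spiro C5, then C6=C7(OMe)–C8(=O)–C9=C10 back to C5. A tetrahydrofuran and a 2-methoxycyclohexa-2,5-dienone share one all-carbon quaternary atom, and C5 is stereogenic only because C7 carries a methoxy group and C9 does not. The two ring arms must therefore be distinguishable from the moment C5 is made. Five stereocentres have to be set: C1 (S), C3 (S), C4 (R), C5 (S) and the exocyclic C1' (S). C3 and C4 are a syn aldol-type pair that an auxiliary can fix absolutely, and C4 can then steer a cycloaddition that creates C5. C1 and C1' lie beyond reliable substrate control and call for a reagent-controlled step. The dienone is a double Michael acceptor within reach of the C4 hydroxymethyl group, so it should appear late and the hydroxyls should be released last under non-basic conditions. The C3 benzylic ether of an electron-rich arene is sensitive to oxidants and strong acid, which argues against any late radical allylic oxidation. The enabling feature is that O2 links the benzylic C3 to C1, and that C1 and C1' are vicinal oxygen-bearing carbons. A C3 hydroxyl can therefore open a trans C1–C1' epoxide at C1, closing the tetrahydrofuran, setting C1 by inversion and freeing the C1' oxygen for aryl ether formation.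

## Retrosynthesis

**C7 oxygenation (32 ⇐ 31 ⇐ 30 ⇐ 29 ⇐ 27).** After the four Si–O bonds, the C7–O bond and the C6=C7 unsaturation are removed, which leads back to enone **27**. The enone already holds the C8 carbonyl and the C9=C10 double bond, so only C7 needs oxygen. The alternative of carrying the dienone through the sequence would expose two acceptor positions to every free hydroxyl. A ring without C8 oxygen would need an allylic oxidation beside a benzylic ether. The forward steps ask for regioselective enolisation (C7 is the only enolisable carbon because C5 is quaternary), oxidation to diosphenol **30** and a base-free O-methylation to **31**.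

**Aryl ether (27 ⇐ 24 + 26).** The C1'–O(aryl) bond is cut. A Mitsunobu reaction joins the two halves convergently and inverts C1', so alcohol **24** must carry the opposite C1' configuration, which is what a trans epoxide delivers. Phenol **26** comes from dihydroconiferyl alcohol **25** in one step.

**Key disconnection (24 ⇐ 23).** The O2–C1 bond is cut, giving the epoxide **23** with a free C3 hydroxyl. Closing O2–C3 instead would pass through a benzylic cation or quinone methide with loose stereocontrol. Closing a C–C bond of the ring would leave C1 and C1' to be set separately. Here one stereospecific step forms the ring and C1 and frees the C1' hydroxyl. The forward reaction needs the C3 hydroxyl to be the only free hydroxyl and the epoxide to be trans with C1 and C1' both (R).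

**Epoxide and protecting-group pattern (23 ⇐ 22 ⇐ 21 ⇐ 20).** The epoxide is traced to the (E)-allylic alcohol **20** by Sharpless epoxidation, so C1 and C1' are set by the tartrate and not by the substrate. A triethylsilyl group on the C3 oxygen and tert-butyldimethylsilyl groups elsewhere allow the selective release that the key step needs.

**Side-chain alkene (20 ⇐ 19 ⇐ 18 ⇐ 17).** The C1=C1' bond is cut by a Horner–Wadsworth–Emmons disconnection to the C1 aldehyde **17**. The ester is reduced while the C8 ketone is still masked as the silyl enol ether left by the cycloaddition, which removes the chemoselectivity problem of reducing an ester beside an enone.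

**Carbocycle and C5 (17 ⇐ 15 + 16).** The C5–C10 and C6–C7 bonds are cut in a Diels–Alder disconnection to the 2-substituted acrolein **15** and the aminosiloxy diene **16**. One step builds the six-membered ring and the quaternary centre and brings the C8 oxygen and the latent C9=C10 double bond. A sigmatropic route onto a preformed cyclohexene would leave C8 unoxidised. Precursor **15** is acyclic with only C3 and C4. The forward reaction must add to the Si face of C5, and C4 is asked to control that.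

**Dienophile (15 ⇐ 14 ⇐ 12).** The C5=C6 methylene is removed (α-methylenation of aldehyde **14**), and the aldehyde is traced to the allyl group of **12** by oxidative cleavage.

**C3–C4 bond (12 ⇐ 11 ⇐ 10 ⇐ 9 ⇐ 6 + 2).** The C3–C4 bond is cut as an Evans syn aldol between imide **6** (from **3** and **4**) and silylated vanillin **2** (from **1**). This sets both centres absolutely in one step; reduction and two selective silylations give **12**.

## Roads not taken

**Alternative 1:** Robinson spiroannulation onto a finished tetrahydrofuran. The cut is C5–C10 plus C6=C7. Under secondary-amine catalysis the C5 aldehyde A2 would add to 1-methoxybut-3-en-2-one A3 and close by aldol condensation to the 2-methoxycyclohexenone A1.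
- Merits: the methoxy group and the C8 oxygen arrive with A3, so the C7 oxygenation of steps 18–20 shrinks to one late C9–C10 dehydrogenation. In this respect it is better than the chosen plan. The acceptor should also approach C5 anti to the cis-disposed C1 and C4 substituents, which is the face required.
- Weak points: C5 of A2 is flanked by two substituted ring carbons, so enamine formation and Michael addition to make a quaternary centre will be slow. A2 is a β-alkoxy aldehyde (C5–C1–O2), so its enamine or enolate can expel O2 and open the ring. A3 is a polymerisable acceptor. A2 still needs its own tetrahydrofuran synthesis with four stereocentres.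
- Comparison: the chosen plan has the longer end game. Against that it makes C5 by cycloaddition before any ring ether exists, so no elimination path is open, and it controls each stereocentre in a separate step.

**Alternative 2:** Palladium-mediated [3+2] annulation. The cut is O2–C1 and C4–C5 at once. A zerovalent palladium catalyst with a chiral phosphine would open the trans vinyl epoxide A6; the alkoxide would add to C1 of the brominated quinone methide A5 and the phenoxide would attack the allyl unit through C5 to give the spirodienone A4.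
- Merits: it is the most convergent route and clearly shorter than the chosen plan. The methoxydienone comes directly from an aromatic precursor, so no ring oxidation is needed.
- Weak points: C1, C4 and C5 are formed in one step. The 1,6-addition at C1 is steered only by the acyclic C1' centre. The phenoxide must alkylate at carbon rather than oxygen, through the branched allyl terminus, and on the correct side of an unsymmetrical ring. A5 is an unhindered quinone methide with a β-aryloxy group and should be short-lived. Afterwards the vinyl group must be cleaved to CH2OH and the bromine removed in the presence of the dienone.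
- Comparison: the chosen plan is longer. It sets against this that every stereocentre comes from a step with a known sense of induction.

**Alternative 3:** Carbenoid C–H insertion closing C3–C4. A divalent rhodium carboxylate dimer would decompose the diazo ester A8, and the carbenoid at C4 would insert into a benzylic C–H bond of the guaiacylmethyl ether on the C1 oxygen to give the tetrahydrofuran ester A7.
- Merits: the C–H bond is benzylic and α to oxygen, five-membered insertion is the favoured mode, and C3 and C4 are made together.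
- Weak points: the carbenoid carbon sits on the quaternary C5, so diazo installation and the insertion are hindered. The C3/C4 outcome relative to C1 and C5 depends on matching with a chiral catalyst. Addition to the C9=C10 alkene and insertion into other activated C–H bonds compete. A7 still needs ester reduction and the whole oxidation of a plain cyclohexene to the methoxydienone, including an allylic oxidation beside the benzylic ether.
- Comparison: it is no shorter than the chosen plan. The chosen plan gets C3 and C4 from an auxiliary aldol of predictable sense and carries the C8 oxygen from the cycloaddition.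

Key step: step 15

Remarks on the chemistry:
- TBS = tert-butyldimethylsilyl, TES = triethylsilyl.
- Spiro compounds are named with the target's locants (C9=C10 enone).
- Cycloadduct **17** is assumed to be the endo isomer (dimethylamino cis to formyl); that centre is lost in step 11.

## Route

Step 1
Reactants: 1 vanillin (4-hydroxy-3-methoxybenzaldehyde)
Product: 2 3-methoxy-4-(TBS-oxy)benzaldehyde
Conditions: TBSCl, imidazole, DMF, 23 °C
Reagents that add atoms: tert-butyldimethylsilyl chloride, CC(C)(C)[Si](C)(C)Cl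
Why: Imidazole-promoted silylation of the phenol; the aryl silyl ether survives the enolate, hydride and oxidation steps and is removed with the other silyl groups in step 21.

Step 2
Reactants: 3 (S)-4-benzyloxazolidin-2-one; 4 pent-4-enoyl chloride
Product: 6 (S)-4-benzyl-3-(pent-4-enoyl)oxazolidin-2-one, via lithium oxazolidinide 5 (not isolated)
Conditions: n-BuLi, THF, −78 °C; then 4, −78 to 0 °C
Reagents that add atoms: none
Why: N-Acylation of the lithiated oxazolidinone with the acid chloride, the standard entry to an imide for an Evans aldol reaction.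

Step 3
Reactants: 6 (S)-4-benzyl-3-(pent-4-enoyl)oxazolidin-2-one; 2 3-methoxy-4-(TBS-oxy)benzaldehyde
Product: 9 (S)-4-benzyl-3-[(2S)-2-{(S)-hydroxy[3-methoxy-4-(TBS-oxy)phenyl]methyl}pent-4-enoyl]oxazolidin-2-one, via (Z)-dibutylboron enolate 7 (not isolated), via dibutylboron aldolate 8 (not isolated)
Conditions: Bu2BOTf, iPr2NEt, CH2Cl2, −78 to 0 °C; then 2, −78 to 0 °C; then pH 7 buffer, MeOH, 30% H2O2, 0 °C
Reagents that add atoms: none
Why: Evans syn aldol reaction: the (Z)-boron enolate reacts through a chair Zimmerman–Traxler transition state on the face away from the benzyl group, which sets C4 and C3 as the required syn pair under auxiliary control. Electron-rich aryl aldehydes are competent acceptors in this reaction.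

Step 4
Reactants: 9 syn-aldol imide
Product: 10 (1S,2R)-1-[3-methoxy-4-(TBS-oxy)phenyl]-2-(prop-2-en-1-yl)propane-1,3-diol
Conditions: LiBH4, MeOH (1 equiv), THF, 0 °C
Reagents that add atoms: none
Why: Reductive cleavage of the imide gives the primary alcohol that becomes the C4 hydroxymethyl group and returns the auxiliary; neither stereocentre is touched.

Step 5
Reactants: 10 diol
Product: 11 (1S,2R)-1-[3-methoxy-4-(TBS-oxy)phenyl]-2-[(TBS-oxy)methyl]pent-4-en-1-ol
Conditions: TBSCl (1.05 equiv), imidazole, CH2Cl2, 0 °C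
Reagents that add atoms: tert-butyldimethylsilyl chloride, CC(C)(C)[Si](C)(C)Cl
Why: Monosilylation: the primary hydroxyl reacts much faster than the hindered secondary benzylic one, so the C4 hydroxymethyl oxygen is masked and cannot compete in step 15.

Step 6
Reactants: 11 primary TBS ether
Product: 12 (4R,5S)-5-[3-methoxy-4-(TBS-oxy)phenyl]-4-[(TBS-oxy)methyl]-5-(TES-oxy)pent-1-ene
Conditions: Et3SiOTf, 2,6-lutidine, CH2Cl2, −78 °C
Reagents that add atoms: triethylsilyl trifluoromethanesulfonate, CC[Si](CC)(CC)OS(=O)(=O)C(F)(F)F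
Why: Silylation of the C3 hydroxyl with the more labile triethylsilyl group, which can later be removed beside TBS ethers. It also prevents lactol formation once C1 is an aldehyde.

Step 7
Reactants: 12 alkene
Product: 14 (3R,4S)-4-[3-methoxy-4-(TBS-oxy)phenyl]-3-[(TBS-oxy)methyl]-4-(TES-oxy)butanal, via 1,2-diol 13 (not isolated)
Conditions: OsO4 (2 mol %), N-methylmorpholine N-oxide, acetone/H2O, 23 °C; then NaIO4, 23 °C
Reagents that add atoms: N-methylmorpholine N-oxide, C[N+]1([O-])CCOCC1 (terminal oxidant; its oxygen is delivered through osmium tetroxide, O=[Os](=O)(=O)=O)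
Why: Lemieux–Johnson-type dihydroxylation and periodate cleavage turn the terminal alkene into the C1 aldehyde. Osmium tetroxide is preferred to ozone, which would attack the electron-rich arene.

Step 8
Reactants: 14 aldehyde
Product: 15 (3R,4S)-4-[3-methoxy-4-(TBS-oxy)phenyl]-3-[(TBS-oxy)methyl]-2-methylidene-4-(TES-oxy)butanal
Conditions: aq. CH2O (37%), pyrrolidine (10 mol %), EtCO2H (10 mol %), iPrOH, 45 °C
Reagents that add atoms: formaldehyde, C=O
Why: Amine-catalysed Mannich condensation–elimination (α-methylenation of an aldehyde) installs C6 as the methylene of a 2-substituted acrolein. C4 is not the enolisable α-carbon, so its configuration is kept.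

Step 9
Reactants: 15 2-substituted acrolein; 16 (E)-3-(TBS-oxy)-N,N-dimethylbuta-1,3-dien-1-amine
Product: 17 (1R,2R)-2-(dimethylamino)-1-{(1S,2R)-1-[3-methoxy-4-(TBS-oxy)phenyl]-3-(TBS-oxy)-1-(TES-oxy)propan-2-yl}-4-(TBS-oxy)cyclohex-3-ene-1-carbaldehyde
Conditions: toluene, 23 to 40 °C, no catalyst; used crude
Reagents that add atoms: none
Why: Normal-demand Diels–Alder reaction of a 1-amino-3-siloxy diene with an α-substituted acrolein; diene polarisation joins its CH2 terminus to C6 and its amino carbon (C10) to C5, so C5 becomes quaternary with the formyl group (C1) and C8 arrives as a silyl enol ether. C5 is set by C4: in the favoured staggered transition state the C4–C3 bond is anti to the incoming diene, CH2OTBS lies over the alkene and the C4 hydrogen lies next to the formyl group (least allylic 1,2-strain), which exposes the Si face of C5. The endo amino centre at C10 is lost in step 11, and enantiopurity rests on step 3, so a minor C5 epimer would be a separable diastereomer.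

Step 10
Reactants: 17 cycloadduct aldehyde
Product: 18 ethyl (E)-3-[(1R,2R)-2-(dimethylamino)-1-{(1S,2R)-1-[3-methoxy-4-(TBS-oxy)phenyl]-3-(TBS-oxy)-1-(TES-oxy)propan-2-yl}-4-(TBS-oxy)cyclohex-3-en-1-yl]prop-2-enoate
Conditions: (EtO)2P(O)CH2CO2Et, NaH, THF, 0 to 23 °C
Reagents that add atoms: triethyl phosphonoacetate, CCOC(=O)CP(=O)(OCC)OCC
Why: Horner–Wadsworth–Emmons olefination of the non-enolisable neopentyl aldehyde gives the (E)-enoate and adds C1' and C2'. The silyl enol ether and the tertiary amine are inert to the phosphonate anion.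

Step 11
Reactants: 18 enoate
Product: 20 (S)-4-[(E)-3-hydroxyprop-1-en-1-yl]-4-{(1S,2R)-1-[3-methoxy-4-(TBS-oxy)phenyl]-3-(TBS-oxy)-1-(TES-oxy)propan-2-yl}cyclohex-2-en-1-one, via silyl-enol-ether allylic alcohol 19 (not isolated)
Conditions: iBu2AlH (3 equiv), CH2Cl2, −78 °C; then 0.1 M aq. HCl, THF, 0 °C, short contact
Reagents that add atoms: none
Why: iBu2AlH reduces the enoate to the (E)-allylic alcohol while C8 is still protected as its silyl enol ether. Dilute acid then hydrolyses the enol ether, and the resulting β-amino ketone loses dimethylamine to give the C9=C10 enone; the hindered secondary TES ether is expected to cleave more slowly than the enol ether.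

Step 12
Reactants: 20 (E)-allylic alcohol
Product: 21 (S)-4-[(2R,3R)-3-(hydroxymethyl)oxiran-2-yl]-4-{(1S,2R)-1-[3-methoxy-4-(TBS-oxy)phenyl]-3-(TBS-oxy)-1-(TES-oxy)propan-2-yl}cyclohex-2-en-1-one
Conditions: Ti(OiPr)4 (0.3 equiv), D-(−)-diethyl tartrate (0.36 equiv), t-BuOOH, 4 Å molecular sieves, CH2Cl2, −20 °C
Reagents that add atoms: tert-butyl hydroperoxide, CC(C)(C)OO
Why: Sharpless asymmetric epoxidation of a primary (E)-allylic alcohol: with D-(−)-tartrate the oxygen is delivered to the face that gives the (2R,3R)-epoxy alcohol, so C1 and C1' are both (R) under reagent control. The enone alkene is not an allylic alcohol and is left alone.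

Step 13
Reactants: 21 epoxy alcohol
Product: 22 (S)-4-{(2R,3R)-3-[(TBS-oxy)methyl]oxiran-2-yl}-4-{(1S,2R)-1-[3-methoxy-4-(TBS-oxy)phenyl]-3-(TBS-oxy)-1-(TES-oxy)propan-2-yl}cyclohex-2-en-1-one
Conditions: TBSCl, imidazole, CH2Cl2, 0 to 23 °C
Reagents that add atoms: tert-butyldimethylsilyl chloride, CC(C)(C)[Si](C)(C)Cl
Why: Silylation of the primary epoxy alcohol, so that only the C3 oxygen can act as nucleophile in step 15 and only the C1' hydroxyl is free in step 17.

Step 14
Reactants: 22 fully silylated epoxide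
Product: 23 (S)-4-{(2R,3R)-3-[(TBS-oxy)methyl]oxiran-2-yl}-4-{(1S,2R)-1-hydroxy-1-[3-methoxy-4-(TBS-oxy)phenyl]-3-(TBS-oxy)propan-2-yl}cyclohex-2-en-1-one
Conditions: HF·pyridine, pyridine, THF, 0 °C
Reagents that add atoms: none
Why: Buffered fluoride cleaves the triethylsilyl ether selectively beside primary alkyl and aryl TBS ethers. The medium is too weakly acidic to open the epoxide, so the hydroxy epoxide can be isolated.

Step 15
Reactants: 23 trans-epoxide with free C3 hydroxyl
Product: 24 (1S,3S,4R,5S)-1-[(1R)-1-hydroxy-2-(TBS-oxy)ethyl]-3-[3-methoxy-4-(TBS-oxy)phenyl]-4-[(TBS-oxy)methyl]-2-oxaspiro[4.5]dec-9-en-8-one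
Conditions: (+)-camphor-10-sulfonic acid (10 mol %), CH2Cl2, 0 °C
Reagents that add atoms: none
Why: Acid-catalysed stereospecific cycloetherification of a 4,5-epoxy alcohol: the sulfonic acid activates the oxirane oxygen and the C3 hydroxyl attacks C1 from the side opposite the C1–O bond (SN2, 5-exo-tet), which forms the O2–C1 bond, closes the tetrahydrofuran and releases the C1' oxygen as a free hydroxyl. The closest known reaction type is the acid-mediated 5-exo opening of trans-disubstituted epoxy alcohols from Sharpless epoxidation to 2-(1-hydroxyalkyl)tetrahydrofurans. C1 is the only new stereocentre; it arises by inversion of the (R)-configured oxirane carbon installed under tartrate control in step 12, C1' keeps its configuration, and C3 is untouched because the benzylic C3–O bond is never broken. Attack at C1 rather than C1' is secured by the exo preference of five-membered closure, by the inductive deactivation of C1' by the adjacent CH2OTBS group and by the gem-disubstitution at C5 that holds the C3 oxygen near C1; the neopentyl character of C1 would slow an external nucleophile but not this tethered one. Among the oxygen nucleophiles only the C3 hydroxyl is free, since the C4 hydroxymethyl and C2' oxygens are silylated. The enone is a second electrophile for the same hydroxyl (addition at C10), but that addition is slower under catalytic acid at 0 °C and reversible, whereas oxirane opening is fast and irreversible. Acid is chosen over an amide base because a C3 alkoxide would invite 1,5-silyl migration from the C4 CH2OTBS group and conjugate addition to the enone.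

Step 16
Reactants: 25 dihydroconiferyl alcohol (4-(3-hydroxypropyl)-2-methoxyphenol)
Product: 26 2-methoxy-4-[3-(TBS-oxy)propyl]phenol
Conditions: TBSCl (1.05 equiv), imidazole, CH2Cl2, 0 °C
Reagents that add atoms: tert-butyldimethylsilyl chloride, CC(C)(C)[Si](C)(C)Cl
Why: Selective silylation of the primary aliphatic hydroxyl with one equivalent of silyl chloride at low temperature; the phenol must stay free as the Mitsunobu nucleophile.

Step 17
Reactants: 24 spiro alcohol; 26 phenol
Product: 27 (1S,3S,4R,5S)-1-[(1S)-1-{2-methoxy-4-[3-(TBS-oxy)propyl]phenoxy}-2-(TBS-oxy)ethyl]-3-[3-methoxy-4-(TBS-oxy)phenyl]-4-[(TBS-oxy)methyl]-2-oxaspiro[4.5]dec-9-en-8-one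
Conditions: PPh3, diisopropyl azodicarboxylate, toluene, 0 to 23 °C
Reagents that add atoms: none
Why: Mitsunobu etherification: the C1' hydroxyl is activated as an oxyphosphonium ion and displaced by the phenoxide with inversion, converting the (R) carbinol from the epoxide into the (S) aryl ether of the target. All other hydroxyls are silylated.

Step 18
Reactants: 27 enone
Product: 29 7-hydroxy derivative of 27 (both C7 epimers; 7-hydroxy-2-oxaspiro[4.5]dec-9-en-8-one core), via potassium dienolate 28 (not isolated)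
Conditions: KN(SiMe3)2, THF, −78 °C; then 2-(phenylsulfonyl)-3-phenyloxaziridine, −78 °C; AcOH quench
Reagents that add atoms: 2-(phenylsulfonyl)-3-phenyloxaziridine, O=S(=O)(c1ccccc1)N1OC1c1ccccc1
Why: Kinetic deprotonation at C7, the only enolisable position because C5 is quaternary, followed by electrophilic hydroxylation of the potassium dienolate with the N-sulfonyloxaziridine (enolate oxidation). The C7 configuration is irrelevant because it is erased in step 19.

Step 19
Reactants: 29 α-hydroxy enone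
Product: 30 (1S,3S,4R,5S)-7-hydroxy-1-[(1S)-1-{2-methoxy-4-[3-(TBS-oxy)propyl]phenoxy}-2-(TBS-oxy)ethyl]-3-[3-methoxy-4-(TBS-oxy)phenyl]-4-[(TBS-oxy)methyl]-2-oxaspiro[4.5]deca-6,9-dien-8-one
Conditions: DMP (1,1,1-triacetoxy-1,1-dihydro-1,2-benziodoxol-3(1H)-one), NaHCO3, CH2Cl2, 0 to 23 °C
Reagents that add atoms: none
Why: Oxidation of the α-hydroxy ketone to the 1,2-dione with the hypervalent iodine reagent. The dione enolises toward C6, the only side with hydrogens, to the conjugated diosphenol.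

Step 20
Reactants: 30 diosphenol
Product: 31 (1S,3S,4R,5S)-7-methoxy-1-[(1S)-1-{2-methoxy-4-[3-(TBS-oxy)propyl]phenoxy}-2-(TBS-oxy)ethyl]-3-[3-methoxy-4-(TBS-oxy)phenyl]-4-[(TBS-oxy)methyl]-2-oxaspiro[4.5]deca-6,9-dien-8-one
Conditions: Me3SiCHN2 (hexanes), MeOH/toluene, 0 to 23 °C
Reagents that add atoms: (trimethylsilyl)diazomethane, C[Si](C)(C)C=[N+]=[N-]
Why: O-Methylation of the acidic diosphenol hydroxyl by diazomethane released from Me3SiCHN2 and methanol. The base-free conditions keep the aryl silyl ether intact, so no phenol is methylated.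

Step 21
Reactants: 31 tetrasilyl ether
Product: 32 (1S,3S,4R,5S)-1-{(1S)-2-hydroxy-1-[4-(3-hydroxypropyl)-2-methoxyphenoxy]ethyl}-3-(4-hydroxy-3-methoxyphenyl)-4-(hydroxymethyl)-7-methoxy-2-oxaspiro[4.5]deca-6,9-dien-8-one (CNP0252711.1)
Conditions: HF·pyridine, pyridine, THF, 0 to 23 °C
Reagents that add atoms: none
Why: Global fluoride-mediated desilylation under buffered, non-basic conditions releases the phenol and the three primary hydroxyls without forming an alkoxide that could add to the dienone.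

## Compound list

1 | vanillin (4-hydroxy-3-methoxybenzaldehyde) | COc1cc(C=O)ccc1O | starting material
2 | 3-methoxy-4-(TBS-oxy)benzaldehyde | COc1cc(C=O)ccc1O[Si](C)(C)C(C)(C)C | intermediate
3 | (S)-4-benzyloxazolidin-2-one | O=C1N[C@@H](Cc2ccccc2)CO1 | starting material
4 | pent-4-enoyl chloride | C=CCCC(=O)Cl | starting material
5 | lithium (S)-4-benzyl-2-oxooxazolidin-3-ide | [Li+].O=C1[N-][C@@H](Cc2ccccc2)CO1 | intermediate
6 | (S)-4-benzyl-3-(pent-4-enoyl)oxazolidin-2-one | C=CCCC(=O)N1C(=O)OC[C@@H]1Cc1ccccc1 | intermediate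
7 | (Z)-dibutylboron enolate of 6 | C=CC/C=C(\OB(CCCC)CCCC)N1C(=O)OC[C@@H]1Cc1ccccc1 | intermediate
8 | dibutylboron aldolate of 9 | C=CC[C@H](C(=O)N1C(=O)OC[C@@H]1Cc1ccccc1)[C@H](OB(CCCC)CCCC)c1ccc(O[Si](C)(C)C(C)(C)C)c(OC)c1 | intermediate
9 | (S)-4-benzyl-3-[(2S)-2-{(S)-hydroxy[3-methoxy-4-(TBS-oxy)phenyl]methyl}pent-4-enoyl]oxazolidin-2-one | C=CC[C@H](C(=O)N1C(=O)OC[C@@H]1Cc1ccccc1)[C@H](O)c1ccc(O[Si](C)(C)C(C)(C)C)c(OC)c1 | intermediate
10 | (1S,2R)-1-[3-methoxy-4-(TBS-oxy)phenyl]-2-(prop-2-en-1-yl)propane-1,3-diol | C=CC[C@H](CO)[C@H](O)c1ccc(O[Si](C)(C)C(C)(C)C)c(OC)c1 | intermediate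
11 | (1S,2R)-1-[3-methoxy-4-(TBS-oxy)phenyl]-2-[(TBS-oxy)methyl]pent-4-en-1-ol | C=CC[C@H](CO[Si](C)(C)C(C)(C)C)[C@H](O)c1ccc(O[Si](C)(C)C(C)(C)C)c(OC)c1 | intermediate
12 | (4R,5S)-5-[3-methoxy-4-(TBS-oxy)phenyl]-4-[(TBS-oxy)methyl]-5-(TES-oxy)pent-1-ene | C=CC[C@H](CO[Si](C)(C)C(C)(C)C)[C@H](O[Si](CC)(CC)CC)c1ccc(O[Si](C)(C)C(C)(C)C)c(OC)c1 | intermediate
13 | (4R,5S)-5-[3-methoxy-4-(TBS-oxy)phenyl]-4-[(TBS-oxy)methyl]-5-(TES-oxy)pentane-1,2-diol (both C2 epimers) | OCC(O)C[C@H](CO[Si](C)(C)C(C)(C)C)[C@H](O[Si](CC)(CC)CC)c1ccc(O[Si](C)(C)C(C)(C)C)c(OC)c1 | intermediate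
14 | (3R,4S)-4-[3-methoxy-4-(TBS-oxy)phenyl]-3-[(TBS-oxy)methyl]-4-(TES-oxy)butanal | O=CC[C@H](CO[Si](C)(C)C(C)(C)C)[C@H](O[Si](CC)(CC)CC)c1ccc(O[Si](C)(C)C(C)(C)C)c(OC)c1 | intermediate
15 | (3R,4S)-4-[3-methoxy-4-(TBS-oxy)phenyl]-3-[(TBS-oxy)methyl]-2-methylidene-4-(TES-oxy)butanal | C=C(C=O)[C@H](CO[Si](C)(C)C(C)(C)C)[C@H](O[Si](CC)(CC)CC)c1ccc(O[Si](C)(C)C(C)(C)C)c(OC)c1 | intermediate
16 | (E)-3-(TBS-oxy)-N,N-dimethylbuta-1,3-dien-1-amine | CN(C)/C=C/C(=C)O[Si](C)(C)C(C)(C)C | starting material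
17 | (1R,2R)-2-(dimethylamino)-1-{(1S,2R)-1-[3-methoxy-4-(TBS-oxy)phenyl]-3-(TBS-oxy)-1-(TES-oxy)propan-2-yl}-4-(TBS-oxy)cyclohex-3-ene-1-carbaldehyde | O=C[C@@]1([C@H](N(C)C)C=C(O[Si](C)(C)C(C)(C)C)CC1)[C@H](CO[Si](C)(C)C(C)(C)C)[C@H](O[Si](CC)(CC)CC)c1ccc(O[Si](C)(C)C(C)(C)C)c(OC)c1 | intermediate
18 | ethyl (E)-3-[(1R,2R)-2-(dimethylamino)-1-{(1S,2R)-1-[3-methoxy-4-(TBS-oxy)phenyl]-3-(TBS-oxy)-1-(TES-oxy)propan-2-yl}-4-(TBS-oxy)cyclohex-3-en-1-yl]prop-2-enoate | CCOC(=O)/C=C/[C@@]1([C@H](N(C)C)C=C(O[Si](C)(C)C(C)(C)C)CC1)[C@H](CO[Si](C)(C)C(C)(C)C)[C@H](O[Si](CC)(CC)CC)c1ccc(O[Si](C)(C)C(C)(C)C)c(OC)c1 | intermediate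
19 | (E)-3-[(1R,2R)-2-(dimethylamino)-1-{(1S,2R)-1-[3-methoxy-4-(TBS-oxy)phenyl]-3-(TBS-oxy)-1-(TES-oxy)propan-2-yl}-4-(TBS-oxy)cyclohex-3-en-1-yl]prop-2-en-1-ol | OC/C=C/[C@@]1([C@H](N(C)C)C=C(O[Si](C)(C)C(C)(C)C)CC1)[C@H](CO[Si](C)(C)C(C)(C)C)[C@H](O[Si](CC)(CC)CC)c1ccc(O[Si](C)(C)C(C)(C)C)c(OC)c1 | intermediate
20 | (S)-4-[(E)-3-hydroxyprop-1-en-1-yl]-4-{(1S,2R)-1-[3-methoxy-4-(TBS-oxy)phenyl]-3-(TBS-oxy)-1-(TES-oxy)propan-2-yl}cyclohex-2-en-1-one | OC/C=C/[C@@]1(C=CC(=O)CC1)[C@H](CO[Si](C)(C)C(C)(C)C)[C@H](O[Si](CC)(CC)CC)c1ccc(O[Si](C)(C)C(C)(C)C)c(OC)c1 | intermediate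
21 | (S)-4-[(2R,3R)-3-(hydroxymethyl)oxiran-2-yl]-4-{(1S,2R)-1-[3-methoxy-4-(TBS-oxy)phenyl]-3-(TBS-oxy)-1-(TES-oxy)propan-2-yl}cyclohex-2-en-1-one | OC[C@H]1O[C@@H]1[C@@]1(C=CC(=O)CC1)[C@H](CO[Si](C)(C)C(C)(C)C)[C@H](O[Si](CC)(CC)CC)c1ccc(O[Si](C)(C)C(C)(C)C)c(OC)c1 | intermediate
22 | (S)-4-{(2R,3R)-3-[(TBS-oxy)methyl]oxiran-2-yl}-4-{(1S,2R)-1-[3-methoxy-4-(TBS-oxy)phenyl]-3-(TBS-oxy)-1-(TES-oxy)propan-2-yl}cyclohex-2-en-1-one | CC(C)(C)[Si](C)(C)OC[C@H]1O[C@@H]1[C@@]1(C=CC(=O)CC1)[C@H](CO[Si](C)(C)C(C)(C)C)[C@H](O[Si](CC)(CC)CC)c1ccc(O[Si](C)(C)C(C)(C)C)c(OC)c1 | intermediate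
23 | (S)-4-{(2R,3R)-3-[(TBS-oxy)methyl]oxiran-2-yl}-4-{(1S,2R)-1-hydroxy-1-[3-methoxy-4-(TBS-oxy)phenyl]-3-(TBS-oxy)propan-2-yl}cyclohex-2-en-1-one | CC(C)(C)[Si](C)(C)OC[C@H]1O[C@@H]1[C@@]1(C=CC(=O)CC1)[C@H](CO[Si](C)(C)C(C)(C)C)[C@H](O)c1ccc(O[Si](C)(C)C(C)(C)C)c(OC)c1 | intermediate
24 | (1S,3S,4R,5S)-1-[(1R)-1-hydroxy-2-(TBS-oxy)ethyl]-3-[3-methoxy-4-(TBS-oxy)phenyl]-4-[(TBS-oxy)methyl]-2-oxaspiro[4.5]dec-9-en-8-one | O=C1CC[C@]2(C=C1)[C@H](CO[Si](C)(C)C(C)(C)C)[C@@H](c1ccc(O[Si](C)(C)C(C)(C)C)c(OC)c1)O[C@@H]2[C@@H](CO[Si](C)(C)C(C)(C)C)O | intermediate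
25 | dihydroconiferyl alcohol (4-(3-hydroxypropyl)-2-methoxyphenol) | COc1cc(CCCO)ccc1O | starting material
26 | 2-methoxy-4-[3-(TBS-oxy)propyl]phenol | COc1cc(CCCO[Si](C)(C)C(C)(C)C)ccc1O | intermediate
27 | (1S,3S,4R,5S)-1-[(1S)-1-{2-methoxy-4-[3-(TBS-oxy)propyl]phenoxy}-2-(TBS-oxy)ethyl]-3-[3-methoxy-4-(TBS-oxy)phenyl]-4-[(TBS-oxy)methyl]-2-oxaspiro[4.5]dec-9-en-8-one | O=C1CC[C@]2(C=C1)[C@H](CO[Si](C)(C)C(C)(C)C)[C@@H](c1ccc(O[Si](C)(C)C(C)(C)C)c(OC)c1)O[C@@H]2[C@H](CO[Si](C)(C)C(C)(C)C)Oc1ccc(CCCO[Si](C)(C)C(C)(C)C)cc1OC | intermediate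
28 | potassium 7,9-dien-8-olate of 27 | [K+].[O-]C1=CC[C@]2(C=C1)[C@H](CO[Si](C)(C)C(C)(C)C)[C@@H](c1ccc(O[Si](C)(C)C(C)(C)C)c(OC)c1)O[C@@H]2[C@H](CO[Si](C)(C)C(C)(C)C)Oc1ccc(CCCO[Si](C)(C)C(C)(C)C)cc1OC | intermediate
29 | 7-hydroxy derivative of 27 (both C7 epimers) | O=C1C(O)C[C@]2(C=C1)[C@H](CO[Si](C)(C)C(C)(C)C)[C@@H](c1ccc(O[Si](C)(C)C(C)(C)C)c(OC)c1)O[C@@H]2[C@H](CO[Si](C)(C)C(C)(C)C)Oc1ccc(CCCO[Si](C)(C)C(C)(C)C)cc1OC | intermediate
30 | (1S,3S,4R,5S)-7-hydroxy-1-[(1S)-1-{2-methoxy-4-[3-(TBS-oxy)propyl]phenoxy}-2-(TBS-oxy)ethyl]-3-[3-methoxy-4-(TBS-oxy)phenyl]-4-[(TBS-oxy)methyl]-2-oxaspiro[4.5]deca-6,9-dien-8-one | O=C1C(O)=C[C@]2(C=C1)[C@H](CO[Si](C)(C)C(C)(C)C)[C@@H](c1ccc(O[Si](C)(C)C(C)(C)C)c(OC)c1)O[C@@H]2[C@H](CO[Si](C)(C)C(C)(C)C)Oc1ccc(CCCO[Si](C)(C)C(C)(C)C)cc1OC | intermediate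
31 | (1S,3S,4R,5S)-7-methoxy-1-[(1S)-1-{2-methoxy-4-[3-(TBS-oxy)propyl]phenoxy}-2-(TBS-oxy)ethyl]-3-[3-methoxy-4-(TBS-oxy)phenyl]-4-[(TBS-oxy)methyl]-2-oxaspiro[4.5]deca-6,9-dien-8-one | COC1=C[C@]2(C=CC1=O)[C@H](CO[Si](C)(C)C(C)(C)C)[C@@H](c1ccc(O[Si](C)(C)C(C)(C)C)c(OC)c1)O[C@@H]2[C@H](CO[Si](C)(C)C(C)(C)C)Oc1ccc(CCCO[Si](C)(C)C(C)(C)C)cc1OC | intermediate
32 | (1S,3S,4R,5S)-1-{(1S)-2-hydroxy-1-[4-(3-hydroxypropyl)-2-methoxyphenoxy]ethyl}-3-(4-hydroxy-3-methoxyphenyl)-4-(hydroxymethyl)-7-methoxy-2-oxaspiro[4.5]deca-6,9-dien-8-one | COC1=C[C@]2(C=CC1=O)[C@H](CO)[C@@H](c1ccc(O)c(OC)c1)O[C@@H]2[C@H](CO)Oc1ccc(CCCO)cc1OC | target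

## Step count and least certain steps

Total: 21 steps. Longest linear sequence: 19 steps (1, 3–15, 17–21, from vanillin); steps 2 and 16 prepare the side components.

**Step 15 (key step).** The most likely failure is partitioning of the C3 hydroxyl between the oxirane carbon C1 and other electrophilic carbons, chiefly conjugate addition at C10 of the enone and, less likely, 6-endo attack at C1'. All three lie within reach of one hydroxyl under acid. The fallback removes the Michael acceptor for the duration of the ring closure. It sets out from **22**: Luche reduction (NaBH4, CeCl3·7H2O, MeOH, −78 °C) should give the C8 allylic alcohol F1 as a mixture of C8 epimers. HF·pyridine/pyridine then frees the C3 hydroxyl to give the hydroxy epoxide F2, and camphorsulfonic acid closes the ring to the spiro diol F3. MnO2 in CH2Cl2 oxidises only the allylic C8 hydroxyl and returns to **24**.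

**Step 9.** The most likely failure is poor facial selectivity at C5, because the directing centre C4 is acyclic and two rotamers about the C4–C5 bond expose opposite faces of the dienophile. The fallback makes the dienophile cyclic. It sets out from **15**:
- Pinnick oxidation (NaClO2, NaH2PO4, 2-methylbut-2-ene, t-BuOH/H2O) gives the acrylic acid F4.
- HF·pyridine/pyridine removes the triethylsilyl group to give the hydroxy acid F5, which lactonises to the trans-disubstituted α-methylene-γ-butyrolactone F6.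
- Diene **16** should add to the exocyclic alkene of this rigid lactone from the face opposite the adjacent C4 CH2OTBS group, giving the spiro cycloadduct F7 with the same C5 configuration as **17**.
- iBu2AlH at −78 °C reduces the lactone to the spiro lactol F8.
- Wittig reaction with Ph3P=CHCO2Et opens it to the hydroxy enoate F9.
- Et3SiOTf/2,6-lutidine returns to **18**.

**Step 11.** The most likely failure is loss of the triethylsilyl group at C3 during the acidic unmasking of the enone, since the aqueous acid that hydrolyses the silyl enol ether can also cleave silyl ethers. The freed hydroxyl could then add to C10. The fallback uses a more labile enol ether and no hydride after the ketone is free. It sets out from **15**: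
- Thermal cycloaddition with trans-1-methoxy-3-(trimethylsilyloxy)buta-1,3-diene (toluene, 80 °C) gives the trimethylsilyl enol ether cycloadduct F10.
- Aqueous citric acid in THF hydrolyses it to the β-methoxy ketone F11.
- DBU eliminates methanol to give the enone aldehyde F12.
- Wittig reaction with Ph3P=CHCHO gives the enone enal F13.
- Aldehyde-selective reduction (NaBH4, MeOH/CH2Cl2, −78 °C) returns to **20**.

**Step 17.** The most likely failure is slow displacement at the C1' oxyphosphonium centre, which is flanked by two oxygen-bearing carbons, so that elimination or N-alkylation of the hydrazide competes. The fallback separates activation from displacement. It sets out from **24**: Tf2O/pyridine (CH2Cl2, −20 °C) gives the C1' triflate F14. The cesium phenoxide F15, made from **26** and Cs2CO3 in DMF, displaces it with inversion at 0 °C and returns to **27**.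

## Further compounds

F1 | step 15 | C8 allylic alcohol from 22 (both C8 epimers): (S)-configured 4-{(2R,3R)-3-[(TBS-oxy)methyl]oxiran-2-yl}-4-{(1S,2R)-1-[3-methoxy-4-(TBS-oxy)phenyl]-3-(TBS-oxy)-1-(TES-oxy)propan-2-yl}cyclohex-2-en-1-ol | CC(C)(C)[Si](C)(C)OC[C@H]1O[C@@H]1[C@@]1(C=CC(O)CC1)[C@H](CO[Si](C)(C)C(C)(C)C)[C@H](O[Si](CC)(CC)CC)c1ccc(O[Si](C)(C)C(C)(C)C)c(OC)c1
F2 | step 15 | hydroxy epoxide with free C3 and C8 hydroxyls (both C8 epimers) | CC(C)(C)[Si](C)(C)OC[C@H]1O[C@@H]1[C@@]1(C=CC(O)CC1)[C@H](CO[Si](C)(C)C(C)(C)C)[C@H](O)c1ccc(O[Si](C)(C)C(C)(C)C)c(OC)c1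
F3 | step 15 | (1S,3S,4R,5S)-1-[(1R)-1-hydroxy-2-(TBS-oxy)ethyl]-3-[3-methoxy-4-(TBS-oxy)phenyl]-4-[(TBS-oxy)methyl]-2-oxaspiro[4.5]dec-9-en-8-ol (both C8 epimers) | OC1CC[C@]2(C=C1)[C@H](CO[Si](C)(C)C(C)(C)C)[C@@H](c1ccc(O[Si](C)(C)C(C)(C)C)c(OC)c1)O[C@@H]2[C@@H](CO[Si](C)(C)C(C)(C)C)O
F4 | step 9 | (3R,4S)-4-[3-methoxy-4-(TBS-oxy)phenyl]-3-[(TBS-oxy)methyl]-2-methylidene-4-(TES-oxy)butanoic acid | C=C(C(=O)O)[C@H](CO[Si](C)(C)C(C)(C)C)[C@H](O[Si](CC)(CC)CC)c1ccc(O[Si](C)(C)C(C)(C)C)c(OC)c1
F5 | step 9 | (3R,4S)-4-hydroxy-4-[3-methoxy-4-(TBS-oxy)phenyl]-3-[(TBS-oxy)methyl]-2-methylidenebutanoic acid | C=C(C(=O)O)[C@H](CO[Si](C)(C)C(C)(C)C)[C@H](O)c1ccc(O[Si](C)(C)C(C)(C)C)c(OC)c1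
F6 | step 9 | (4R,5S)-5-[3-methoxy-4-(TBS-oxy)phenyl]-4-[(TBS-oxy)methyl]-3-methylidenedihydrofuran-2(3H)-one | O=C1C(=C)[C@H](CO[Si](C)(C)C(C)(C)C)[C@@H](c2ccc(O[Si](C)(C)C(C)(C)C)c(OC)c2)O1
F7 | step 9 | spiro cycloadduct: 6-(dimethylamino)-8-(TBS-oxy)-3-[3-methoxy-4-(TBS-oxy)phenyl]-4-[(TBS-oxy)methyl]-2-oxaspiro[4.5]dec-7-en-1-one (C5 as in 17, amino group cis to the lactone carbonyl) | O=C1[C@@]2([C@H](N(C)C)C=C(O[Si](C)(C)C(C)(C)C)CC2)[C@H](CO[Si](C)(C)C(C)(C)C)[C@@H](c2ccc(O[Si](C)(C)C(C)(C)C)c(OC)c2)O1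
F8 | step 9 | spiro lactol from F7 (both C1 epimers) | OC1[C@@]2([C@H](N(C)C)C=C(O[Si](C)(C)C(C)(C)C)CC2)[C@H](CO[Si](C)(C)C(C)(C)C)[C@@H](c2ccc(O[Si](C)(C)C(C)(C)C)c(OC)c2)O1
F9 | step 9 | ethyl (E)-3-[(1R,2R)-2-(dimethylamino)-1-{(1S,2R)-1-hydroxy-1-[3-methoxy-4-(TBS-oxy)phenyl]-3-(TBS-oxy)propan-2-yl}-4-(TBS-oxy)cyclohex-3-en-1-yl]prop-2-enoate | CCOC(=O)/C=C/[C@@]1([C@H](N(C)C)C=C(O[Si](C)(C)C(C)(C)C)CC1)[C@H](CO[Si](C)(C)C(C)(C)C)[C@H](O)c1ccc(O[Si](C)(C)C(C)(C)C)c(OC)c1
F10 | step 11 | 2-methoxy-4-(trimethylsilyloxy)cyclohex-3-ene-1-carbaldehyde cycloadduct of 15 (C5 as in 17, methoxy cis to formyl) | O=C[C@@]1([C@H](OC)C=C(O[Si](C)(C)C)CC1)[C@H](CO[Si](C)(C)C(C)(C)C)[C@H](O[Si](CC)(CC)CC)c1ccc(O[Si](C)(C)C(C)(C)C)c(OC)c1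
F11 | step 11 | 2-methoxy-4-oxocyclohexane-1-carbaldehyde from F10 | O=C[C@@]1([C@H](OC)CC(=O)CC1)[C@H](CO[Si](C)(C)C(C)(C)C)[C@H](O[Si](CC)(CC)CC)c1ccc(O[Si](C)(C)C(C)(C)C)c(OC)c1
F12 | step 11 | 1-{(1S,2R)-1-[3-methoxy-4-(TBS-oxy)phenyl]-3-(TBS-oxy)-1-(TES-oxy)propan-2-yl}-4-oxocyclohex-2-ene-1-carbaldehyde (C5 as in 20) | O=C[C@@]1(C=CC(=O)CC1)[C@H](CO[Si](C)(C)C(C)(C)C)[C@H](O[Si](CC)(CC)CC)c1ccc(O[Si](C)(C)C(C)(C)C)c(OC)c1
F13 | step 11 | (E)-3-[1-{(1S,2R)-1-[3-methoxy-4-(TBS-oxy)phenyl]-3-(TBS-oxy)-1-(TES-oxy)propan-2-yl}-4-oxocyclohex-2-en-1-yl]prop-2-enal (C5 as in 20) | O=C/C=C/[C@@]1(C=CC(=O)CC1)[C@H](CO[Si](C)(C)C(C)(C)C)[C@H](O[Si](CC)(CC)CC)c1ccc(O[Si](C)(C)C(C)(C)C)c(OC)c1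
F14 | step 17 | C1' (R)-trifluoromethanesulfonate of 24 | O=C1CC[C@]2(C=C1)[C@H](CO[Si](C)(C)C(C)(C)C)[C@@H](c1ccc(O[Si](C)(C)C(C)(C)C)c(OC)c1)O[C@@H]2[C@@H](CO[Si](C)(C)C(C)(C)C)OS(=O)(=O)C(F)(F)F
F15 | step 17 | cesium 2-methoxy-4-[3-(TBS-oxy)propyl]phenoxide | [Cs+].COc1cc(CCCO[Si](C)(C)C(C)(C)C)ccc1[O-]
A1 | alternative 1 | spiro 2-methoxycyclohex-2-enone with all five stereocentres (7-methoxy-2-oxaspiro[4.5]dec-6-en-8-one, fully silylated) | COC1=C[C@]2(CCC1=O)[C@H](CO[Si](C)(C)C(C)(C)C)[C@@H](c1ccc(O[Si](C)(C)C(C)(C)C)c(OC)c1)O[C@@H]2[C@H](CO[Si](C)(C)C(C)(C)C)Oc1ccc(CCCO[Si](C)(C)C(C)(C)C)cc1OC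
A2 | alternative 1 | tetrahydrofuran-3-carbaldehyde bearing the C1 side chain, C3 aryl and C4 silyloxymethyl groups (C5 epimerisable) | O=CC1[C@H](CO[Si](C)(C)C(C)(C)C)[C@@H](c2ccc(O[Si](C)(C)C(C)(C)C)c(OC)c2)O[C@@H]1[C@H](CO[Si](C)(C)C(C)(C)C)Oc1ccc(CCCO[Si](C)(C)C(C)(C)C)cc1OC
A3 | alternative 1 | 1-methoxybut-3-en-2-one | COCC(=O)C=C
A4 | alternative 2 | 10-bromo spirodienone with a vinyl group on C4 | COC1=C[C@]2(C(Br)=CC1=O)[C@H](C=C)[C@@H](c1ccc(O[Si](C)(C)C(C)(C)C)c(OC)c1)O[C@@H]2[C@H](CO[Si](C)(C)C(C)(C)C)Oc1ccc(CCCO[Si](C)(C)C(C)(C)C)cc1OC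
A5 | alternative 2 | 2-bromo-6-methoxy para-quinone methide carrying the C1' aryl ether side chain | COC1=CC(=C[C@H](CO[Si](C)(C)C(C)(C)C)Oc2ccc(CCCO[Si](C)(C)C(C)(C)C)cc2OC)C(Br)=CC1=O
A6 | alternative 2 | (2R,3R)-2-[3-methoxy-4-(TBS-oxy)phenyl]-3-ethenyloxirane (trans) | C=C[C@H]1O[C@@H]1c1ccc(O[Si](C)(C)C(C)(C)C)c(OC)c1
A7 | alternative 3 | spiro tetrahydrofuran with a methyl ester on C4 and the aryl group on C3 | C1CC[C@]2(C=C1)[C@H](C(=O)OC)[C@@H](c1ccc(O[Si](C)(C)C(C)(C)C)c(OC)c1)O[C@@H]2[C@H](CO[Si](C)(C)C(C)(C)C)Oc1ccc(CCCO[Si](C)(C)C(C)(C)C)cc1OC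
A8 | alternative 3 | methyl 2-diazo-2-(cyclohex-2-en-1-yl)acetate with the C1 guaiacylmethyl ether and C1' aryl ether side chain on the quaternary carbon | COC(=O)C(=[N+]=[N-])[C@]1(C=CCCC1)[C@H](OCc1ccc(O[Si](C)(C)C(C)(C)C)c(OC)c1)[C@H](CO[Si](C)(C)C(C)(C)C)Oc1ccc(CCCO[Si](C)(C)C(C)(C)C)cc1OC
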